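**Retrosynthetic overview**
The strategy rests on the oxolane ring O1–C2–C3–C4–C5. The C2 catechol ring, the C3 hydroxymethyl group (C9) and the C4 hydroxyl all sit on one face (the less stable cis-2,3 pattern), and C4 also carries the benzylic carbon C7'.
The C7'–aryl bond is cut first. The veratryl ring is added as an aryl nucleophile to the CH2 of a spiro-oxirane at C4/C7', and the oxirane oxygen is delivered to a C4=C7' exocyclic alkene under guidance of the cis C9 hydroxyl.
C5 is traced back to a lactone carbonyl. The α-methylene-γ-butyrolactone is cut at C2–C3 and O1–C5 into 3,4-bis(benzyloxy)benzaldehyde and a five-carbon 2-(methoxycarbonyl)allylboronate, which is built from methyl acrylate and TBSOCH2CHO.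
Ring order: the oxolane ring is closed first, as a lactone, in the key step. The spiro-oxirane at C4 is then made and opened again, and both arenes are bought.
Key step: step 4

Assumption: the (R)-configured phosphoric acid is taken to expose the Re face of the aryl aldehyde, as it does with allyl and crotyl pinacolboronates. If this boronate responds with the opposite sense, the (S)-acid is used and nothing else changes.

**Step 1**
Reactants: 1 (tert-butyldimethylsilyloxy)acetaldehyde; 2 methyl acrylate
Product: 3 methyl 4-(tert-butyldimethylsilyloxy)-3-hydroxy-2-methylidenebutanoate (racemic)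
Conditions: DABCO (0.5 equiv), 2 (3 equiv), MeOH, rt
Reagents that add atoms: none
Why: Morita–Baylis–Hillman reaction, in which the amine adds to the acrylate, the α-carbon attacks the reactive α-silyloxy aldehyde and the amine is expelled; the new carbinol centre is racemic, which is harmless because it becomes sp2 in step 3.

**Step 2**
Reactants: 3 methyl 4-(tert-butyldimethylsilyloxy)-3-hydroxy-2-methylidenebutanoate
Product: 4 methyl 3-acetoxy-4-(tert-butyldimethylsilyloxy)-2-methylidenebutanoate (racemic)
Conditions: Ac2O, pyridine, DMAP (cat.), CH2Cl2, 0 °C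
Reagents that add atoms: acetic anhydride, CC(=O)OC(C)=O
Why: Routine O-acetylation turns the secondary allylic hydroxyl into a leaving group for allylic substitution and leaves the silyl ether and the acrylate untouched.

**Step 3**
Reactants: 4 methyl 3-acetoxy-4-(tert-butyldimethylsilyloxy)-2-methylidenebutanoate
Product: 5 methyl (E)-4-(tert-butyldimethylsilyloxy)-2-[(4,4,5,5-tetramethyl-1,3,2-dioxaborolan-2-yl)methyl]but-2-enoate (CH2OTBS cis to CH2B and trans to CO2Me)
Conditions: B2pin2 (1.1 equiv), Pd2(dba)3 (2.5 mol %), toluene, 50 °C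
Reagents that add atoms: bis(pinacolato)diboron, CC1(C)OB(OC1(C)C)B1OC(C)(C)C(C)(C)O1
Why: Palladium-catalysed allylic borylation of a Morita–Baylis–Hillman acetate (overall SN2'), in which zerovalent palladium ionises the acetate, the acetate-activated diboron transmetallates and the C–B bond forms at the unsubstituted CH2 terminus, so the conjugated trisubstituted alkene should place CH2OTBS away from the ester; a minor geometric isomer can be removed on silica because the pinacol ester tolerates chromatography.

**Step 4**
Reactants: 5 methyl (E)-4-(tert-butyldimethylsilyloxy)-2-[(pinacolboryl)methyl]but-2-enoate; 6 3,4-bis(benzyloxy)benzaldehyde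
Product: 8 (4R,5R)-5-[3,4-bis(benzyloxy)phenyl]-4-[(tert-butyldimethylsilyloxy)methyl]-3-methylideneoxolan-2-one (cis lactone), via syn-homoallylic pinacol borate 7 (not isolated)
Conditions: (R)-TRIP [(R)-3,3'-bis(2,4,6-triisopropylphenyl)-1,1'-binaphthyl-2,2'-diyl hydrogen phosphate] (10 mol %), toluene, 0 °C → rt
Reagents that add atoms: none
Why: The acid hydrogen-bonds to a pinacol oxygen of 5 while its P=O contacts the formyl hydrogen of 6, which makes boron more Lewis acidic, so the aldehyde binds boron and C2–C3 forms through a closed Zimmerman–Traxler chair that shifts the double bond to C4=C7' and gives borate 7. The closest known reaction types are the acid-catalysed addition of 2-(alkoxycarbonyl)allylboronates to aldehydes with lactonisation in the same pot and the chiral phosphoric acid catalysed crotylboration of aromatic aldehydes with pinacol boronates, and this step joins the two. The only ring closed is the oxolane ring O1–C2–C3–C4–C5, formed at the lactone level by 5-exo-trig attack of the C2 borate oxygen on the methyl ester with loss of MeOBpin. C3 relative to C2 is fixed by the alkene geometry of 5, because an equatorial aryl group and an axial CH2OTBS (cis to CH2B) in the chair lead to the syn borate and hence the cis lactone, while the absolute sense at C2 (Re-face attack, R) comes from the binaphthyl pocket of the catalyst. The step needs syn diastereoselection, attack on one aldehyde face and no later ionisation of the electron-rich benzylic C2–O bond. These are secured by the geometrically pure and configurationally stable boronate, by the negligible uncatalysed background of this electron-poor boronate, and by the weak acid at low temperature.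

**Step 5**
Reactants: 8 cis α-methylene lactone
Product: 9 (4R,5R)-5-[3,4-bis(benzyloxy)phenyl]-4-[(tert-butyldimethylsilyloxy)methyl]-3-methylideneoxolan-2-ol (lactol, mixture of anomers at C5 of the target numbering)
Conditions: DIBAL-H (1.1 equiv), CH2Cl2, −78 °C; aq Rochelle salt
Reagents that add atoms: none
Why: Partial lactone reduction with one equivalent of DIBAL-H at −78 °C proceeds by 1,2-hydride delivery and stops at the lactol level until work-up; C2 and C3 are not involved, and the new anomeric centre disappears in step 6.

**Step 6**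
Reactants: 9 α-methylene lactol
Product: 10 tert-butyl({(2R,3R)-2-[3,4-bis(benzyloxy)phenyl]-4-methylideneoxolan-3-yl}methoxy)dimethylsilane
Conditions: Et3SiH (4 equiv), BF3·OEt2 (1.5 equiv), CH2Cl2, −78 °C; Et3N then aq NaHCO3 at −78 °C
Reagents that add atoms: none
Why: Ionic deoxygenation of a lactol, in which BF3 activates the anomeric hydroxyl as a leaving group and the silane delivers hydride to C5; at −78 °C the benzylic C2–O1 bond and the exocyclic alkene should stay in place, and any early loss of the silyl group is harmless because step 7 removes it.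

**Step 7**
Reactants: 10 silyl ether of the 4-methylideneoxolane
Product: 11 {(2R,3R)-2-[3,4-bis(benzyloxy)phenyl]-4-methylideneoxolan-3-yl}methanol
Conditions: TBAF (1.2 equiv), THF, 0 °C → rt
Reagents that add atoms: none
Why: Fluoride cleaves the Si–O bond, driven by the strong Si–F bond, and frees the primary C9 hydroxyl needed as a directing group; the benzyl ethers, the alkene and the cyclic ether are inert to TBAF.

**Step 8**
Reactants: 11 homoallylic alcohol
Product: 12 {(3S,6R,7R)-6-[3,4-bis(benzyloxy)phenyl]-1,5-dioxaspiro[2.4]heptan-7-yl}methanol (oxirane oxygen cis to CH2OH and to the aryl group)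
Conditions: VO(acac)2 (5 mol %), t-BuOOH (1.5 equiv, decane solution), CH2Cl2, 0 °C → rt
Reagents that add atoms: tert-butyl hydroperoxide, CC(C)(C)OO
Why: Hydroxyl-directed vanadium-catalysed epoxidation of a homoallylic alcohol, in which the C9 alkoxide and the alkyl peroxide bind to the same pentavalent vanadium centre, so oxygen is passed to the alkene face that carries CH2OH and C4 is set with O4 cis to C9 and to the C2 aryl group.

**Step 9**
Reactants: 13 4-bromo-1,2-dimethoxybenzene (4-bromoveratrole)
Product: 14 3,4-dimethoxyphenylmagnesium bromide (titrated THF solution)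
Conditions: Mg turnings, I2 (cat.), THF, gentle reflux → rt
Reagents that add atoms: magnesium, [Mg]
Why: Classical Grignard formation by magnesium insertion into an aryl bromide, to which the two methyl ethers are inert.

**Step 10**
Reactants: 12 spiro-epoxy alcohol; 14 3,4-dimethoxyphenylmagnesium bromide
Product: 15 (3R,4R,5R)-5-[3,4-bis(benzyloxy)phenyl]-3-(3,4-dimethoxybenzyl)-4-(hydroxymethyl)oxolan-3-ol
Conditions: 14 (4 equiv), CuI (20 mol %), THF, −30 → 0 °C; aq NH4Cl
Reagents that add atoms: none
Why: Copper-catalysed opening of a 2,2-disubstituted oxirane by an aryl Grignard reagent, with SN2 attack at the unhindered CH2 (C7') driven by release of ring strain, so the C4–O bond and the C4 configuration are untouched; the excess reagent takes up the C9 hydroxyl proton, and internal attack by that oxygen is blocked because it lies on the same face as the oxirane oxygen.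

**Step 11**
Reactants: 15 bis-benzyl ether
Product: 16 (3R,4R,5R)-5-(3,4-dihydroxyphenyl)-3-(3,4-dimethoxybenzyl)-4-(hydroxymethyl)oxolan-3-ol (CNP0115253.1)
Conditions: H2 (1 atm), 10% Pd/C, EtOAc–EtOH, rt, stopped as soon as 15 is consumed; work-up under argon
Reagents that add atoms: none
Why: Catalytic hydrogenolysis of aryl benzyl ethers is much faster than cleavage of the cyclic benzylic C2–O1 bond, so a short exposure at atmospheric pressure should free only the catechol without touching a stereocentre.

**Compound list**
1 | (tert-butyldimethylsilyloxy)acetaldehyde | O=CCO[Si](C)(C)C(C)(C)C | starting material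
2 | methyl acrylate | C=CC(=O)OC | starting material
3 | methyl 4-(tert-butyldimethylsilyloxy)-3-hydroxy-2-methylidenebutanoate (racemic) | C=C(C(=O)OC)C(O)CO[Si](C)(C)C(C)(C)C | intermediate
4 | methyl 3-acetoxy-4-(tert-butyldimethylsilyloxy)-2-methylidenebutanoate (racemic) | C=C(C(=O)OC)C(OC(C)=O)CO[Si](C)(C)C(C)(C)C | intermediate
5 | methyl (E)-4-(tert-butyldimethylsilyloxy)-2-[(4,4,5,5-tetramethyl-1,3,2-dioxaborolan-2-yl)methyl]but-2-enoate | COC(=O)/C(CB1OC(C)(C)C(C)(C)O1)=C/CO[Si](C)(C)C(C)(C)C | intermediate
6 | 3,4-bis(benzyloxy)benzaldehyde | O=Cc1ccc(OCc2ccccc2)c(OCc2ccccc2)c1 | starting material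
7 | syn-homoallylic pinacol borate (C2 R, C3 R; methyl ester still open) | C=C(C(=O)OC)[C@H](CO[Si](C)(C)C(C)(C)C)[C@@H](OB1OC(C)(C)C(C)(C)O1)c1ccc(OCc2ccccc2)c(OCc2ccccc2)c1 | intermediate
8 | (4R,5R)-5-[3,4-bis(benzyloxy)phenyl]-4-[(tert-butyldimethylsilyloxy)methyl]-3-methylideneoxolan-2-one | C=C1C(=O)O[C@@H](c2ccc(OCc3ccccc3)c(OCc3ccccc3)c2)[C@H]1CO[Si](C)(C)C(C)(C)C | intermediate
9 | (4R,5R)-5-[3,4-bis(benzyloxy)phenyl]-4-[(tert-butyldimethylsilyloxy)methyl]-3-methylideneoxolan-2-ol (anomer mixture) | C=C1C(O)O[C@@H](c2ccc(OCc3ccccc3)c(OCc3ccccc3)c2)[C@H]1CO[Si](C)(C)C(C)(C)C | intermediate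
10 | tert-butyl({(2R,3R)-2-[3,4-bis(benzyloxy)phenyl]-4-methylideneoxolan-3-yl}methoxy)dimethylsilane | C=C1CO[C@@H](c2ccc(OCc3ccccc3)c(OCc3ccccc3)c2)[C@H]1CO[Si](C)(C)C(C)(C)C | intermediate
11 | {(2R,3R)-2-[3,4-bis(benzyloxy)phenyl]-4-methylideneoxolan-3-yl}methanol | C=C1CO[C@@H](c2ccc(OCc3ccccc3)c(OCc3ccccc3)c2)[C@H]1CO | intermediate
12 | {(3S,6R,7R)-6-[3,4-bis(benzyloxy)phenyl]-1,5-dioxaspiro[2.4]heptan-7-yl}methanol | C1O[C@]12CO[C@@H](c3ccc(OCc4ccccc4)c(OCc4ccccc4)c3)[C@H]2CO | intermediate
13 | 4-bromo-1,2-dimethoxybenzene | COc1ccc(Br)cc1OC | starting material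
14 | 3,4-dimethoxyphenylmagnesium bromide | COc1ccc([Mg]Br)cc1OC | intermediate
15 | (3R,4R,5R)-5-[3,4-bis(benzyloxy)phenyl]-3-(3,4-dimethoxybenzyl)-4-(hydroxymethyl)oxolan-3-ol | COc1ccc(C[C@]2(O)CO[C@@H](c3ccc(OCc4ccccc4)c(OCc4ccccc4)c3)[C@H]2CO)cc1OC | intermediate
16 | (3R,4R,5R)-5-(3,4-dihydroxyphenyl)-3-(3,4-dimethoxybenzyl)-4-(hydroxymethyl)oxolan-3-ol (CNP0115253.1) | COc1ccc(C[C@]2(O)CO[C@@H](c3ccc(O)c(O)c3)[C@H]2CO)cc1OC | target

**Total step count:** 11
**Longest linear sequence:** 10 steps (steps 1–8, 10 and 11; step 9 is a one-step side branch)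

**Steps most likely to fail**

Step 4. The ester-bearing, γ-substituted boronate is a weak nucleophile, so turnover under a weak chiral acid may be slow. Its extra bulk may also erode the face discrimination seen with simple crotylboronates.
The fallback gives up asymmetric catalysis for a racemic addition followed by resolution. It sets out from 5 and 6. Sc(OTf)3 (10 mol %) in toluene at rt, a Lewis acid catalysis established for this class of boronate, should pass through the racemic syn borate F1. The same chair control should then give the racemic cis lactone F2. The enantiomers are separated by preparative chromatography on a polysaccharide-based chiral stationary phase. The (4S,5S)-lactone F3 is set aside, and the (4R,5R)-enantiomer is compound 8, where the route is rejoined.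

Step 6. Three processes may compete under BF3: ionisation of the electron-rich benzylic C2–O1 bond with loss of the cis-2,3 relation, hydride delivery with allylic transposition, and migration of the exocyclic double bond into the ring.
The fallback avoids Lewis acid and never breaks a bond at C2. It sets out from 8. Excess DIBAL-H (CH2Cl2, −78 → 0 °C) should reduce the lactone fully to the ene-diol F4. TsCl, Et3N and catalytic DMAP at 0 °C should sulfonylate only the primary allylic hydroxyl, giving the primary allylic tosylate F5. NaH in THF at 0 °C then closes the ring by a 5-exo-tet Williamson etherification through the C2 oxygen, with retention at C2, and this gives compound 10.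

Step 8. The face that carries the directing CH2OH is also shielded by the C2 aryl group, and a homoallylic hydroxyl binds vanadium less firmly than an allylic one. Facial selectivity may therefore be poor, and the acid-sensitive spiro-oxirane may rearrange.
The fallback sets C4 by steric substrate control in a carbonyl addition instead. It sets out from 10. Lemieux–Johnson cleavage (OsO4 cat., NaIO4, 2,6-lutidine, dioxane–H2O) should give the oxolan-3-one F6. 3,4-Dimethoxybenzylmagnesium chloride F7 is made from 3,4-dimethoxybenzyl chloride and Mg in THF. It is premixed with anhydrous CeCl3 to suppress enolisation at C3 and β-elimination of the silyloxy group, and it is added at −78 °C. Attack should come from the face opposite to the C3 and C2 substituents, which leaves O4 cis to both in the silyl ether F8. TBAF in THF then gives compound 15, where the route is rejoined.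

**Further compounds**
F1 | step 4 | racemic syn-homoallylic pinacol borate | C=C(C(=O)OC)[C@H](CO[Si](C)(C)C(C)(C)C)[C@@H](OB1OC(C)(C)C(C)(C)O1)c1ccc(OCc2ccccc2)c(OCc2ccccc2)c1.C=C(C(=O)OC)[C@@H](CO[Si](C)(C)C(C)(C)C)[C@H](OB1OC(C)(C)C(C)(C)O1)c1ccc(OCc2ccccc2)c(OCc2ccccc2)c1
F2 | step 4 | racemic cis-5-[3,4-bis(benzyloxy)phenyl]-4-[(tert-butyldimethylsilyloxy)methyl]-3-methylideneoxolan-2-one | C=C1C(=O)O[C@@H](c2ccc(OCc3ccccc3)c(OCc3ccccc3)c2)[C@H]1CO[Si](C)(C)C(C)(C)C.C=C1C(=O)O[C@H](c2ccc(OCc3ccccc3)c(OCc3ccccc3)c2)[C@@H]1CO[Si](C)(C)C(C)(C)C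
F3 | step 4 | (4S,5S)-5-[3,4-bis(benzyloxy)phenyl]-4-[(tert-butyldimethylsilyloxy)methyl]-3-methylideneoxolan-2-one | C=C1C(=O)O[C@H](c2ccc(OCc3ccccc3)c(OCc3ccccc3)c2)[C@@H]1CO[Si](C)(C)C(C)(C)C
F4 | step 6 | (1R,2R)-1-[3,4-bis(benzyloxy)phenyl]-2-[(tert-butyldimethylsilyloxy)methyl]-3-methylidenebutane-1,4-diol | C=C(CO)[C@H](CO[Si](C)(C)C(C)(C)C)[C@@H](O)c1ccc(OCc2ccccc2)c(OCc2ccccc2)c1
F5 | step 6 | (3R,4R)-4-[3,4-bis(benzyloxy)phenyl]-3-[(tert-butyldimethylsilyloxy)methyl]-4-hydroxy-2-methylidenebutyl 4-methylbenzenesulfonate | C=C(COS(=O)(=O)c1ccc(C)cc1)[C@H](CO[Si](C)(C)C(C)(C)C)[C@@H](O)c1ccc(OCc2ccccc2)c(OCc2ccccc2)c1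
F6 | step 8 | (4R,5R)-5-[3,4-bis(benzyloxy)phenyl]-4-[(tert-butyldimethylsilyloxy)methyl]oxolan-3-one | O=C1CO[C@@H](c2ccc(OCc3ccccc3)c(OCc3ccccc3)c2)[C@H]1CO[Si](C)(C)C(C)(C)C
F7 | step 8 | 3,4-dimethoxybenzylmagnesium chloride | COc1ccc(C[Mg]Cl)cc1OC
F8 | step 8 | (3R,4R,5R)-5-[3,4-bis(benzyloxy)phenyl]-4-[(tert-butyldimethylsilyloxy)methyl]-3-(3,4-dimethoxybenzyl)oxolan-3-ol | COc1ccc(C[C@]2(O)CO[C@@H](c3ccc(OCc4ccccc4)c(OCc4ccccc4)c3)[C@H]2CO[Si](C)(C)C(C)(C)C)cc1OC
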